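**Strategy**

Everything rests on the C1–C6 bond of the 7-oxabicyclo[4.1.0]heptan-2-one core, the bond shared by the oxirane and the cyclohexanone. It is closed by an intramolecular Corey–Chaykovsky reaction: a diphenylsulfonium ylide at C6 attacks a methyl ketone that becomes C1, so one operation forms the carbocycle and the oxirane and sets C1 and C6. The feature used is that C1 is the hydrogen-free, methyl-bearing oxirane carbon: its carbonyl oxygen becomes the oxirane oxygen, delivered axially and therefore cis to the equatorial C4 substituent. The precursor is an acyclic 3-silyloxy-heptan-2-one carrying the C4 stereocentre, a 1-silylvinyl placeholder for the dienone and a terminal sulfonium salt.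

Key step: step 8

Ring numbering used below: C1 = methyl-bearing oxirane carbon, C2 = ring ketone carbon, C3 = carbon bearing the tiglate, C4 = carbon bearing the side chain, C5 = CH2, C6 = oxirane CH, O7 = oxirane oxygen.

Remark: C2 is carried as a silyl ether through the ring closure and oxidised afterwards, because a free C2 carbonyl would offer the ylide a competing 5-exo addition.

**Route**

Step 1
Reactants: 1 (1-bromoethenyl)trimethylsilane; 2 2-isopropoxy-4,4,5,5-tetramethyl-1,3,2-dioxaborolane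
Product: 4 4,4,5,5-tetramethyl-2-[1-(trimethylsilyl)ethenyl]-1,3,2-dioxaborolane, via alkenyl Grignard reagent 3 (not isolated)
Conditions: Mg turnings, THF, 40 °C; then 2, −78 °C to rt
Reagents that add atoms: none
Why: Magnesium insertion followed by borylation of the alkenyl Grignard reagent with the isopropoxy boronate is the standard boronic ester synthesis; no stereocentre is formed.

Step 2
Reactants: 4 4,4,5,5-tetramethyl-2-[1-(trimethylsilyl)ethenyl]-1,3,2-dioxaborolane; 5 5,6-dihydro-2H-pyran-2-one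
Product: 6 (4R)-4-[1-(trimethylsilyl)ethenyl]oxan-2-one
Conditions: [Rh(cod)OH]2 (2.5 mol%), (R)-BINAP (6 mol%), dioxane/H2O 10:1, 50 °C
Reagents that add atoms: none
Why: Rhodium-catalysed asymmetric 1,4-addition of an alkenylboron reagent (Hayashi–Miyaura reaction) to the unsaturated lactone should set the future C4 centre, with (R)-BINAP chosen by the established facial sense for cyclic enones and this lactone.

Step 3
Reactants: 6 (4R)-4-[1-(trimethylsilyl)ethenyl]oxan-2-one
Product: 7 (5R)-2-ethoxy-7-hydroxy-5-[1-(trimethylsilyl)ethenyl]hept-1-en-3-one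
Conditions: ethyl vinyl ether, t-BuLi, THF, −78 to 0 °C; then 6, −78 °C; H2O quench
Reagents that add atoms: ethyl vinyl ether, C=COCC
Why: tert-Butyllithium metalates ethyl vinyl ether at its α-vinyl carbon to give (1-ethoxyethenyl)lithium, an acyl-anion equivalent whose 1,2-addition to the δ-lactone should stop at the lithium hemiketal, which opens on quench to the hydroxy ketone; no stereocentre is formed.

Step 4
Reactants: 7 (5R)-2-ethoxy-7-hydroxy-5-[1-(trimethylsilyl)ethenyl]hept-1-en-3-one
Product: 8 (3R,5R)-2-ethoxy-5-[1-(trimethylsilyl)ethenyl]hept-1-ene-3,7-diol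
Conditions: (S)-Me-CBS (0.2 equiv), catecholborane (3 equiv), toluene, −78 °C; then H2O
Reagents that add atoms: none
Why: Corey–Bakshi–Shibata reduction should treat the sp2 1-ethoxyvinyl group as the large and the CH2 chain as the small substituent, so the (S)-catalyst gives the 3R carbinol (future C2–O, cis to the C4 group); any C3 epimer is a separable diastereomer.

Step 5
Reactants: 8 (3R,5R)-2-ethoxy-5-[1-(trimethylsilyl)ethenyl]hept-1-ene-3,7-diol
Product: 9 (3R,5R)-3,7-bis[(tert-butyldimethylsilyl)oxy]-2-ethoxy-5-[1-(trimethylsilyl)ethenyl]hept-1-ene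
Conditions: TBSCl (2.5 equiv), imidazole, DMF, rt
Reagents that add atoms: tert-butyldimethylsilyl chloride, CC(C)(C)[Si](C)(C)Cl
Why: Standard silylation of both hydroxyl groups under basic conditions should leave the acid-labile enol ether intact.

Step 6
Reactants: 9 (3R,5R)-3,7-bis[(tert-butyldimethylsilyl)oxy]-2-ethoxy-5-[1-(trimethylsilyl)ethenyl]hept-1-ene
Product: 10 (3R,5R)-3-[(tert-butyldimethylsilyl)oxy]-7-hydroxy-5-[1-(trimethylsilyl)ethenyl]heptan-2-one
Conditions: AcOH/THF/H2O 3:1:1, rt
Reagents that add atoms: water, O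
Why: Mild aqueous acid should hydrolyse the 1-ethoxyvinyl group to the methyl ketone and cleave the primary silyl ether, while the hindered secondary silyl ether next to the ketone survives (known primary-over-secondary TBS selectivity).

Step 7
Reactants: 10 (3R,5R)-3-[(tert-butyldimethylsilyl)oxy]-7-hydroxy-5-[1-(trimethylsilyl)ethenyl]heptan-2-one
Product: 12 [(3S,5R)-5-[(tert-butyldimethylsilyl)oxy]-6-oxo-3-[1-(trimethylsilyl)ethenyl]heptyl]diphenylsulfonium trifluoromethanesulfonate, via primary triflate 11 (not isolated)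
Conditions: Tf2O (1.05 equiv), 2,6-di-tert-butyl-4-methylpyridine, CH2Cl2, −78 °C; then Ph2S (5 equiv), −78 °C to rt
Reagents that add atoms: trifluoromethanesulfonic anhydride, O=S(=O)(OS(=O)(=O)C(F)(F)F)C(F)(F)F; diphenyl sulfide, c1ccc(Sc2ccccc2)cc1
Why: O-Triflation at low temperature (ketone untouched) followed by SN2 alkylation of diphenyl sulfide by the primary triflate is the standard synthesis of S-alkyl diphenylsulfonium salts; the descriptor change at the branched carbon is a priority effect only.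

Step 8
Reactants: 12 [(3S,5R)-5-[(tert-butyldimethylsilyl)oxy]-6-oxo-3-[1-(trimethylsilyl)ethenyl]heptyl]diphenylsulfonium trifluoromethanesulfonate
Product: 15 tert-butyldimethyl{[(1S,2R,4R,6S)-1-methyl-4-[1-(trimethylsilyl)ethenyl]-7-oxabicyclo[4.1.0]heptan-2-yl]oxy}silane, via sulfonium ylide 13 (not isolated), via oxido sulfonium betaine 14 (not isolated)
Conditions: LiN(SiMe3)2 (1.05 equiv), THF, −78 °C to 0 °C
Reagents that add atoms: none
Why: LiN(SiMe3)2 removes one of the two C6 protons, the only α-protons of the S-alkyl diphenylsulfonium group and far more acidic than the ketone α-protons, and the ylide adds 6-exo-trig to the methyl ketone to give the β-oxido sulfonium betaine (C6–C1 bond), whose alkoxide then displaces Ph2S 3-exo-tet with inversion at C6. This is the intramolecular Corey–Chaykovsky epoxidation, the reaction type that operates in the known epoxy-annulations of keto-substituted nucleophiles with vinylsulfonium salts. Both new stereocentres (C1, C6) follow from a chair transition state in which the C4 silylvinyl group, the C2 silyloxy group and the C1 methyl group are equatorial while the oxido and sulfonio groups are trans-diaxial, which places the oxirane oxygen cis to the C4 substituent and to C2–O; the forming bond is also anti to the C2–O bond (polar Felkin–Anh arrangement). The opposite oxirane would require closure from a ring-flipped betaine with three syn-axial groups at C2, C4 and C6 and should therefore not form. Regioselectivity is secured because C1 is the only carbonyl in 12 (C2 is still a silyl ether, so no 5-exo addition can compete) and because the diphenylsulfonium group has no other α-hydrogen.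

Step 9
Reactants: 15 tert-butyldimethyl{[(1S,2R,4R,6S)-1-methyl-4-[1-(trimethylsilyl)ethenyl]-7-oxabicyclo[4.1.0]heptan-2-yl]oxy}silane
Product: 16 (1R,2R,4S,6S)-1-methyl-4-[1-(trimethylsilyl)ethenyl]-7-oxabicyclo[4.1.0]heptan-2-ol
Conditions: TBAF, AcOH, THF, 0 °C to rt
Reagents that add atoms: none
Why: Buffered fluoride desilylation should leave the vinylsilane and the oxirane intact, and the cis relation of the hydroxyl and the oxirane oxygen rules out a Payne rearrangement; no centre changes (descriptor changes are priority effects).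

Step 10
Reactants: 16 (1R,2R,4S,6S)-1-methyl-4-[1-(trimethylsilyl)ethenyl]-7-oxabicyclo[4.1.0]heptan-2-ol
Product: 17 (1S,4R,6S)-1-methyl-4-[1-(trimethylsilyl)ethenyl]-7-oxabicyclo[4.1.0]heptan-2-one
Conditions: Dess–Martin periodinane, NaHCO3, CH2Cl2, rt
Reagents that add atoms: none
Why: Buffered Dess–Martin oxidation converts secondary epoxy alcohols into α,β-epoxy ketones without opening the oxirane.

Step 11
Reactants: 17 (1S,4R,6S)-1-methyl-4-[1-(trimethylsilyl)ethenyl]-7-oxabicyclo[4.1.0]heptan-2-one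
Product: 19 (1S,3S,4R,6S)-3-hydroxy-1-methyl-4-[1-(trimethylsilyl)ethenyl]-7-oxabicyclo[4.1.0]heptan-2-one, via potassium enolate 18 (not isolated)
Conditions: KN(SiMe3)2, THF, −78 °C; then 2-(phenylsulfonyl)-3-phenyloxaziridine, −78 °C; H2O quench
Reagents that add atoms: 2-(phenylsulfonyl)-3-phenyloxaziridine, O=S(=O)(c1ccccc1)N1OC1c1ccccc1
Why: Davis enolate hydroxylation; C3 is the only enolisable position (C1 is quaternary) and the oxidant should approach anti to the adjacent C4 substituent, giving the 3,4-trans (diequatorial, also thermodynamically preferred) hydroxy ketone.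

Step 12
Reactants: 19 (1S,3S,4R,6S)-3-hydroxy-1-methyl-4-[1-(trimethylsilyl)ethenyl]-7-oxabicyclo[4.1.0]heptan-2-one
Product: 20 (1S,3S,4R,6S)-1-methyl-2-oxo-4-[1-(trimethylsilyl)ethenyl]-7-oxabicyclo[4.1.0]heptan-3-yl (2E)-2-methylbut-2-enoate
Conditions: tigloyl chloride, pyridine, DMAP (cat.), CH2Cl2, 0 °C
Reagents that add atoms: (2E)-2-methylbut-2-enoyl chloride (tigloyl chloride), C/C=C(\C)C(=O)Cl
Why: DMAP-catalysed acylation of the secondary α-hydroxy ketone; the E geometry comes from the reagent and no stereocentre is touched.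

Step 13
Reactants: 20 (1S,3S,4R,6S)-1-methyl-2-oxo-4-[1-(trimethylsilyl)ethenyl]-7-oxabicyclo[4.1.0]heptan-3-yl (2E)-2-methylbut-2-enoate
Product: 21 (1S,3S,4R,6S)-4-(1-iodoethenyl)-1-methyl-2-oxo-7-oxabicyclo[4.1.0]heptan-3-yl (2E)-2-methylbut-2-enoate
Conditions: N-iodosuccinimide, MeCN/ClCH2CN 4:1, 0 °C to rt, dark
Reagents that add atoms: N-iodosuccinimide, O=C1CCC(=O)N1I
Why: ipso-Iododesilylation of the 1,1-disubstituted vinylsilane is a known route to 2-iodo-1-alkenes; the electron-poor tiglate alkene should not react.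

Step 14
Reactants: 22 2-methylbut-3-yn-2-ol
Product: 23 (3E)-2-methyl-4-(tributylstannyl)but-3-en-2-ol
Conditions: Bu3SnH, PdCl2(PPh3)2 (2 mol%), THF, 0 °C to rt
Reagents that add atoms: tributyltin hydride, CCCC[SnH](CCCC)CCCC
Why: Palladium-catalysed syn-hydrostannation; the tertiary carbinol steers tin to the terminal carbon, so the E-alkenylstannane should predominate.

Step 15
Reactants: 21 (1S,3S,4R,6S)-4-(1-iodoethenyl)-1-methyl-2-oxo-7-oxabicyclo[4.1.0]heptan-3-yl (2E)-2-methylbut-2-enoate; 23 (3E)-2-methyl-4-(tributylstannyl)but-3-en-2-ol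
Product: 24 (1S,3S,4S,6S)-4-[(4E)-5-hydroxy-5-methyl-3-oxohexa-1,4-dien-2-yl]-1-methyl-2-oxo-7-oxabicyclo[4.1.0]heptan-3-yl (2E)-2-methylbut-2-enoate (target)
Conditions: Pd2(dba)3 (2.5 mol%), AsPh3 (20 mol%), CO (3 atm), THF, 40 °C
Reagents that add atoms: carbon monoxide, [C-]#[O+]
Why: Carbonylative Stille coupling of a vinyl iodide, CO and a vinylstannane gives unsymmetrical divinyl ketones under neutral conditions with retention of both alkene geometries; CO pressure should favour insertion over direct coupling.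

**Compound list**

1 | (1-bromoethenyl)trimethylsilane | C=C(Br)[Si](C)(C)C | starting material
2 | 2-isopropoxy-4,4,5,5-tetramethyl-1,3,2-dioxaborolane | CC(C)OB1OC(C)(C)C(C)(C)O1 | starting material
3 | bromo[1-(trimethylsilyl)ethenyl]magnesium (not isolated) | C=C([Mg]Br)[Si](C)(C)C | intermediate
4 | 4,4,5,5-tetramethyl-2-[1-(trimethylsilyl)ethenyl]-1,3,2-dioxaborolane | C=C(B1OC(C)(C)C(C)(C)O1)[Si](C)(C)C | intermediate
5 | 5,6-dihydro-2H-pyran-2-one | O=C1C=CCCO1 | starting material
6 | (4R)-4-[1-(trimethylsilyl)ethenyl]oxan-2-one | C=C([Si](C)(C)C)[C@@H]1CCOC(=O)C1 | intermediate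
7 | (5R)-2-ethoxy-7-hydroxy-5-[1-(trimethylsilyl)ethenyl]hept-1-en-3-one | C=C(OCC)C(=O)C[C@@H](CCO)C(=C)[Si](C)(C)C | intermediate
8 | (3R,5R)-2-ethoxy-5-[1-(trimethylsilyl)ethenyl]hept-1-ene-3,7-diol | C=C(OCC)[C@H](O)C[C@@H](CCO)C(=C)[Si](C)(C)C | intermediate
9 | (3R,5R)-3,7-bis[(tert-butyldimethylsilyl)oxy]-2-ethoxy-5-[1-(trimethylsilyl)ethenyl]hept-1-ene | C=C(OCC)[C@H](O[Si](C)(C)C(C)(C)C)C[C@@H](CCO[Si](C)(C)C(C)(C)C)C(=C)[Si](C)(C)C | intermediate
10 | (3R,5R)-3-[(tert-butyldimethylsilyl)oxy]-7-hydroxy-5-[1-(trimethylsilyl)ethenyl]heptan-2-one | CC(=O)[C@H](O[Si](C)(C)C(C)(C)C)C[C@@H](CCO)C(=C)[Si](C)(C)C | intermediate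
11 | (3R,5R)-5-[(tert-butyldimethylsilyl)oxy]-6-oxo-3-[1-(trimethylsilyl)ethenyl]heptyl trifluoromethanesulfonate (not isolated) | CC(=O)[C@H](O[Si](C)(C)C(C)(C)C)C[C@@H](CCOS(=O)(=O)C(F)(F)F)C(=C)[Si](C)(C)C | intermediate
12 | [(3S,5R)-5-[(tert-butyldimethylsilyl)oxy]-6-oxo-3-[1-(trimethylsilyl)ethenyl]heptyl]diphenylsulfonium trifluoromethanesulfonate | CC(=O)[C@H](O[Si](C)(C)C(C)(C)C)C[C@@H](CC[S+](c1ccccc1)c1ccccc1)C(=C)[Si](C)(C)C.[O-]S(=O)(=O)C(F)(F)F | intermediate
13 | sulfonium ylide of 12, carbanion on the sulfur-bearing carbon (not isolated) | CC(=O)[C@H](O[Si](C)(C)C(C)(C)C)C[C@@H](C[CH-][S+](c1ccccc1)c1ccccc1)C(=C)[Si](C)(C)C | intermediate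
14 | cyclohexane betaine: C1 oxido and C6 diphenylsulfonio trans-diaxial; C1 methyl, C2 silyloxy and C4 silylvinyl equatorial (not isolated) | C=C([Si](C)(C)C)[C@@H]1C[C@@H]([S+](c2ccccc2)c2ccccc2)[C@](C)([O-])[C@H](O[Si](C)(C)C(C)(C)C)C1 | intermediate
15 | tert-butyldimethyl{[(1S,2R,4R,6S)-1-methyl-4-[1-(trimethylsilyl)ethenyl]-7-oxabicyclo[4.1.0]heptan-2-yl]oxy}silane (oxirane O, C2–O and C4 group all cis) | C=C([Si](C)(C)C)[C@@H]1C[C@@H]2O[C@]2(C)[C@H](O[Si](C)(C)C(C)(C)C)C1 | intermediate
16 | (1R,2R,4S,6S)-1-methyl-4-[1-(trimethylsilyl)ethenyl]-7-oxabicyclo[4.1.0]heptan-2-ol (same spatial arrangement as 15) | C=C([Si](C)(C)C)[C@@H]1C[C@@H]2O[C@]2(C)[C@H](O)C1 | intermediate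
17 | (1S,4R,6S)-1-methyl-4-[1-(trimethylsilyl)ethenyl]-7-oxabicyclo[4.1.0]heptan-2-one | C=C([Si](C)(C)C)[C@@H]1C[C@@H]2O[C@]2(C)C(=O)C1 | intermediate
18 | potassium C2–C3 enolate of 17 (not isolated) | C=C([Si](C)(C)C)[C@@H]1C[C@@H]2O[C@]2(C)C(O[K])=C1 | intermediate
19 | (1S,3S,4R,6S)-3-hydroxy-1-methyl-4-[1-(trimethylsilyl)ethenyl]-7-oxabicyclo[4.1.0]heptan-2-one (3-OH trans to C4 group and to oxirane O) | C=C([Si](C)(C)C)[C@@H]1C[C@@H]2O[C@]2(C)C(=O)[C@H]1O | intermediate
20 | (1S,3S,4R,6S)-1-methyl-2-oxo-4-[1-(trimethylsilyl)ethenyl]-7-oxabicyclo[4.1.0]heptan-3-yl (2E)-2-methylbut-2-enoate | C=C([Si](C)(C)C)[C@@H]1C[C@@H]2O[C@]2(C)C(=O)[C@H]1OC(=O)/C(C)=C/C | intermediate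
21 | (1S,3S,4R,6S)-4-(1-iodoethenyl)-1-methyl-2-oxo-7-oxabicyclo[4.1.0]heptan-3-yl (2E)-2-methylbut-2-enoate | C=C(I)[C@@H]1C[C@@H]2O[C@]2(C)C(=O)[C@H]1OC(=O)/C(C)=C/C | intermediate
22 | 2-methylbut-3-yn-2-ol | CC(C)(O)C#C | starting material
23 | (3E)-2-methyl-4-(tributylstannyl)but-3-en-2-ol | CCCC[Sn](CCCC)(CCCC)/C=C/C(C)(C)O | intermediate
24 | (1S,3S,4S,6S)-4-[(4E)-5-hydroxy-5-methyl-3-oxohexa-1,4-dien-2-yl]-1-methyl-2-oxo-7-oxabicyclo[4.1.0]heptan-3-yl (2E)-2-methylbut-2-enoate | C=C(C(=O)/C=C/C(C)(C)O)[C@@H]1C[C@@H]2O[C@]2(C)C(=O)[C@H]1OC(=O)/C(C)=C/C | target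

**Step count**

Total steps: 15. Longest linear sequence: 14 (steps 1–13 and 15; step 14 is a one-step branch).

**Steps most likely to fail**

Step 8 (key step). The base or the ylide may enolise the methyl ketone instead of adding to it. Addition may also partition into gauche betaines that cannot close and are lost by ring contraction or reversion. The fallback closes the same C1–C6 bond as an alkene and lets the C2 hydroxyl deliver the oxygen. It sets out from 10 through triflate 11, which is trapped with PPh3 (CH2Cl2, −78 °C to rt) to give [(3S,5R)-5-[(tert-butyldimethylsilyl)oxy]-6-oxo-3-[1-(trimethylsilyl)ethenyl]heptyl]triphenylphosphonium triflate F1. KN(SiMe3)2 in THF then effects an intramolecular Wittig olefination to tert-butyldimethyl{[(1R,5R)-2-methyl-5-[1-(trimethylsilyl)ethenyl]cyclohex-2-en-1-yl]oxy}silane F2. TBAF should give (1R,5R)-2-methyl-5-[1-(trimethylsilyl)ethenyl]cyclohex-2-en-1-ol F3. Hydroxyl-directed epoxidation (VO(acac)2, t-BuOOH, CH2Cl2) should place the oxirane syn to the hydroxyl and comes back to the route at 16.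

Step 2. Transmetallation of the hindered 1-silylalkenyl boronate may be slow, so protodeboronation or low enantioselectivity may take over. The fallback sets out from Grignard reagent 3 and lactone 5: a copper-catalysed 1,4-addition without chiral ligand (CuI, Me3SiCl, THF, −78 °C) should give racemic 4-[1-(trimethylsilyl)ethenyl]oxan-2-one F4. Resolution by preparative chromatography on a chiral stationary phase returns to the route at 6.

Step 7. Diphenyl sulfide is a weak nucleophile, so the triflate may instead be consumed by intramolecular O-alkylation through the silyl ether oxygen or by decomposition on warming. The fallback sets out from 10 and builds the sulfonium group from sulfur outwards. Substitution of the hydroxyl with PhSSPh/Bu3P (THF, rt) should give (3R,5S)-3-[(tert-butyldimethylsilyl)oxy]-7-(phenylsulfanyl)-5-[1-(trimethylsilyl)ethenyl]heptan-2-one F5. Copper-catalysed S-arylation with diphenyliodonium triflate (Cu(OAc)2 cat., 1,2-dichloroethane, 100 °C) comes back to the route at 12.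

**Further compounds**

F1 | step 8 | [(3S,5R)-5-[(tert-butyldimethylsilyl)oxy]-6-oxo-3-[1-(trimethylsilyl)ethenyl]heptyl]triphenylphosphonium trifluoromethanesulfonate | CC(=O)[C@H](O[Si](C)(C)C(C)(C)C)C[C@@H](CC[P+](c1ccccc1)(c1ccccc1)c1ccccc1)C(=C)[Si](C)(C)C.[O-]S(=O)(=O)C(F)(F)F
F2 | step 8 | tert-butyldimethyl{[(1R,5R)-2-methyl-5-[1-(trimethylsilyl)ethenyl]cyclohex-2-en-1-yl]oxy}silane | C=C([Si](C)(C)C)[C@@H]1CC=C(C)[C@H](O[Si](C)(C)C(C)(C)C)C1
F3 | step 8 | (1R,5R)-2-methyl-5-[1-(trimethylsilyl)ethenyl]cyclohex-2-en-1-ol | C=C([Si](C)(C)C)[C@@H]1CC=C(C)[C@H](O)C1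
F4 | step 2 | racemic 4-[1-(trimethylsilyl)ethenyl]oxan-2-one | C=C([Si](C)(C)C)C1CCOC(=O)C1
F5 | step 7 | (3R,5S)-3-[(tert-butyldimethylsilyl)oxy]-7-(phenylsulfanyl)-5-[1-(trimethylsilyl)ethenyl]heptan-2-one | CC(=O)[C@H](O[Si](C)(C)C(C)(C)C)C[C@@H](CCSc1ccccc1)C(=C)[Si](C)(C)C
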